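The flavanone pyranone ring is disconnected at O1–C2 and C4–C4a, which leaves an 8-aryl apigenin carrying a 4-aryl-3,5-dialkoxyphenol and a chiral C2–C3–C4 unit. The key step is a one-flask [3+3] annulation: Mitsunobu etherification of the single free phenol (the future O1) with an (R)-3-aryl-3-hydroxypropanoate sets C2 as (S) by inversion, and TFA/TFAA then closes C4 onto C4a. It exploits the 1,3-relationship of O1 and the electron-rich ortho carbon C4a of flavanone ring A, whose two open positions are equivalent. The precursors are a pentabenzylated biaryl phenol from a Suzuki coupling and a benzyl carbonate-protected β-hydroxy ester.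

Key step: step 9

Remark: the target defines only C2; the configuration of the hindered C6–C8'' biaryl axis is not specified, so the axis is formed without control and both rotamers are taken as the target.

Step 1
Reactants: 1 apigenin
Product: 2 tri-O-benzylapigenin [5,7-bis(benzyloxy)-2-[4-(benzyloxy)phenyl]-4H-chromen-4-one]
Conditions: BnBr (excess), K2CO3, TBAI (cat.), DMF, 80 °C
Reagents that add atoms: benzyl bromide, BrCc1ccccc1
Why: Williamson etherification of all three phenols; excess reagent and heat are needed because the 5-OH is hydrogen-bonded to the C4 carbonyl and is alkylated last.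

Step 2
Reactants: 2 tri-O-benzylapigenin
Product: 3 tri-O-benzyl-8-iodoapigenin [5,7-bis(benzyloxy)-2-[4-(benzyloxy)phenyl]-8-iodo-4H-chromen-4-one]
Conditions: I2, CF3CO2Ag, CH2Cl2, 0 °C to rt, dark
Reagents that add atoms: iodine, II
Why: Electrophilic aromatic iodination; with the 5-oxygen alkylated, C8 (flanked by the small ring oxygen and one benzyloxy group) should be attacked in preference to C6 (between two benzyloxy groups), and the B ring is deactivated by conjugation to the enone.

Step 3
Reactants: 4 3,5-bis(benzyloxy)phenol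
Product: 5 TIPS ether [3,5-bis(benzyloxy)phenoxy]triisopropylsilane
Conditions: TIPSCl, imidazole, DMF, rt
Reagents that add atoms: chlorotriisopropylsilane, CC(C)[Si](Cl)(C(C)C)C(C)C
Why: Silylation of the phenol gives a base-stable ether whose bulk later shields the two ring positions next to it.

Step 4
Reactants: 5 TIPS ether
Product: 7 {2,6-bis(benzyloxy)-4-[(triisopropylsilyl)oxy]phenyl}boronic acid, via aryllithium 6 (not isolated)
Conditions: n-BuLi, THF, 0 °C; then B(OiPr)3, −78 °C to rt; aq. NH4Cl
Reagents that add atoms: triisopropyl borate, CC(C)OB(OC(C)C)OC(C)C; water, O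
Why: Directed ortho-metalation; the C–H between the two benzyloxy groups is acidified by both oxygens and lies away from the bulky, weakly directing silyloxy group, and the aryllithium is trapped by the borate and hydrolysed to the boronic acid.

Step 5
Reactants: 3 tri-O-benzyl-8-iodoapigenin; 7 arylboronic acid
Product: 9 biaryl phenol [5,7-bis(benzyloxy)-8-[2,6-bis(benzyloxy)-4-hydroxyphenyl]-2-[4-(benzyloxy)phenyl]-4H-chromen-4-one], via TIPS biaryl 8 (not isolated)
Conditions: Pd(OAc)2 (5 mol%), SPhos (10 mol%), K3PO4, toluene/H2O (10:1), 90 °C; then TBAF, THF, rt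
Reagents that add atoms: none
Why: Suzuki–Miyaura coupling with the bulky, electron-rich biaryl phosphine SPhos, a ligand suited to joining two di-ortho-substituted partners; the electron-poor flavone iodide should add readily to zerovalent palladium, and fluoride then cleaves the Si–O bond in the same flask.

Step 6
Reactants: 10 4-hydroxybenzoic acid
Product: 11 4-{[(benzyloxy)carbonyl]oxy}benzoic acid
Conditions: CbzCl, NaOH (2 equiv), H2O/acetone, 0 °C; then HCl to pH 2
Reagents that add atoms: benzyl chloroformate, O=C(Cl)OCc1ccccc1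
Why: Schotten–Baumann acylation of the phenoxide; any mixed anhydride formed at the carboxylate is hydrolysed back in the aqueous base, and the carbonate later makes the benzylic carbon resistant to ionisation and is removed by hydrogenolysis.

Step 7
Reactants: 11 4-{[(benzyloxy)carbonyl]oxy}benzoic acid; 12 mono-tert-butyl malonate [3-(tert-butoxy)-3-oxopropanoic acid]
Product: 14 tert-butyl 3-(4-{[(benzyloxy)carbonyl]oxy}phenyl)-3-oxopropanoate, via acid chloride 13 (not isolated)
Conditions: (COCl)2, DMF (cat.), CH2Cl2, rt; then 12, MgCl2, Et3N, MeCN, 0 °C to rt; aq. citric acid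
Reagents that add atoms: none
Why: Acid chloride formation followed by decarboxylative Claisen condensation of the magnesium enolate of the malonic half-ester; the mild Et3N/MgCl2 conditions should leave the aryl carbonate intact.

Step 8
Reactants: 14 β-keto ester
Product: 15 tert-butyl (3R)-3-(4-{[(benzyloxy)carbonyl]oxy}phenyl)-3-hydroxypropanoate
Conditions: RuCl(p-cymene)[(R,R)-TsDPEN] (1 mol%), HCO2H/Et3N (5:2), CH2Cl2, 30 °C
Reagents that add atoms: none
Why: Noyori–Ikariya asymmetric transfer hydrogenation of an aryl ketone; the CH/π contact between the aryl group and the p-cymene ligand fixes the face of hydride delivery, so the (R,R)-ligand should give the (R)-carbinol, the same spatial sense as (R)-1-phenylethanol from acetophenone.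

Step 9
Reactants: 9 biaryl phenol; 15 (R)-β-hydroxy ester
Product: 18 protected flavanone–flavone [benzyl 4-[(2S)-5,7-bis(benzyloxy)-6-{5,7-bis(benzyloxy)-2-[4-(benzyloxy)phenyl]-4-oxo-4H-chromen-8-yl}-4-oxo-3,4-dihydro-2H-chromen-2-yl]phenyl carbonate], via ether ester 16 (not isolated), via ether acid 17 (not isolated)
Conditions: PPh3, DIAD, toluene, 0 °C to rt; then TFA/CH2Cl2 (1:2), TFAA, 0 °C to rt
Reagents that add atoms: none
Why: PPh3/DIAD turn the (R)-carbinol of 15 into an alkoxyphosphonium ion that the phenoxide of 9 (its only free OH, the future O1) displaces by SN2 to give the (S)-ether 16, after which TFA cleaves the tert-butyl ester and TFAA converts acid 17 into a mixed anhydride that acylates the neighbouring ring carbon. The closest known reaction types are the Mitsunobu etherification of phenols with secondary benzylic β-hydroxy esters and the anhydride-mediated cyclisation of 3-aryloxypropanoic acids to chroman-4-ones. The pyranone ring is closed in the second stage by a 6-exo-trig intramolecular Friedel–Crafts acylation that joins C4 to C4a. C2 is controlled by the configuration of 15, which is transferred with inversion; the electron-poor benzyl carbonate on the para oxygen destabilises a benzylic cation, so neither the phosphonium stage nor the acid stage should erode it. The step needs O-alkylation at one oxygen and acylation at one carbon: the two benzyl ethers leave a single phenol, the two open ring positions beside it are equivalent by symmetry and activated by all three oxygens, and the flavone ring is deactivated and cannot close a six-membered ring. A short, cold acid stage keeps tert-butylation and trifluoroacetylation of the ring from competing with the intramolecular closure.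

Step 10
Reactants: 18 protected flavanone–flavone
Product: 19 target [(2S)-5,7-dihydroxy-6-[5,7-dihydroxy-2-(4-hydroxyphenyl)-4-oxo-4H-chromen-8-yl]-2-(4-hydroxyphenyl)-2,3-dihydro-4H-chromen-4-one]
Conditions: H2 (1 atm), 10% Pd/C, THF/MeOH, rt
Reagents that add atoms: none
Why: Hydrogenolysis of the five benzyl ethers and of the benzyl carbonate (which loses CO2) under neutral conditions, which should leave the base-sensitive C2 stereocentre, the flavone C2=C3 bond and both ketones untouched at 1 atm and room temperature.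

Compound list
1 | apigenin | O=c1cc(-c2ccc(O)cc2)oc2cc(O)cc(O)c12 | starting material
2 | 5,7-bis(benzyloxy)-2-[4-(benzyloxy)phenyl]-4H-chromen-4-one | O=c1cc(-c2ccc(OCc3ccccc3)cc2)oc2cc(OCc3ccccc3)cc(OCc3ccccc3)c12 | intermediate
3 | 5,7-bis(benzyloxy)-2-[4-(benzyloxy)phenyl]-8-iodo-4H-chromen-4-one | O=c1cc(-c2ccc(OCc3ccccc3)cc2)oc2c(I)c(OCc3ccccc3)cc(OCc3ccccc3)c12 | intermediate
4 | 3,5-bis(benzyloxy)phenol | Oc1cc(OCc2ccccc2)cc(OCc2ccccc2)c1 | starting material
5 | [3,5-bis(benzyloxy)phenoxy]triisopropylsilane | CC(C)[Si](C(C)C)(C(C)C)Oc1cc(OCc2ccccc2)cc(OCc2ccccc2)c1 | intermediate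
6 | {2,6-bis(benzyloxy)-4-[(triisopropylsilyl)oxy]phenyl}lithium | [Li]c1c(OCc2ccccc2)cc(O[Si](C(C)C)(C(C)C)C(C)C)cc1OCc1ccccc1 | intermediate
7 | {2,6-bis(benzyloxy)-4-[(triisopropylsilyl)oxy]phenyl}boronic acid | OB(O)c1c(OCc2ccccc2)cc(O[Si](C(C)C)(C(C)C)C(C)C)cc1OCc1ccccc1 | intermediate
8 | 5,7-bis(benzyloxy)-8-{2,6-bis(benzyloxy)-4-[(triisopropylsilyl)oxy]phenyl}-2-[4-(benzyloxy)phenyl]-4H-chromen-4-one | O=c1cc(-c2ccc(OCc3ccccc3)cc2)oc2c(-c3c(OCc4ccccc4)cc(O[Si](C(C)C)(C(C)C)C(C)C)cc3OCc3ccccc3)c(OCc3ccccc3)cc(OCc3ccccc3)c12 | intermediate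
9 | 5,7-bis(benzyloxy)-8-[2,6-bis(benzyloxy)-4-hydroxyphenyl]-2-[4-(benzyloxy)phenyl]-4H-chromen-4-one | O=c1cc(-c2ccc(OCc3ccccc3)cc2)oc2c(-c3c(OCc4ccccc4)cc(O)cc3OCc3ccccc3)c(OCc3ccccc3)cc(OCc3ccccc3)c12 | intermediate
10 | 4-hydroxybenzoic acid | OC(=O)c1ccc(O)cc1 | starting material
11 | 4-{[(benzyloxy)carbonyl]oxy}benzoic acid | OC(=O)c1ccc(OC(=O)OCc2ccccc2)cc1 | intermediate
12 | 3-(tert-butoxy)-3-oxopropanoic acid (mono-tert-butyl malonate) | CC(C)(C)OC(=O)CC(=O)O | starting material
13 | 4-{[(benzyloxy)carbonyl]oxy}benzoyl chloride | ClC(=O)c1ccc(OC(=O)OCc2ccccc2)cc1 | intermediate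
14 | tert-butyl 3-(4-{[(benzyloxy)carbonyl]oxy}phenyl)-3-oxopropanoate | CC(C)(C)OC(=O)CC(=O)c1ccc(OC(=O)OCc2ccccc2)cc1 | intermediate
15 | tert-butyl (3R)-3-(4-{[(benzyloxy)carbonyl]oxy}phenyl)-3-hydroxypropanoate | CC(C)(C)OC(=O)C[C@@H](O)c1ccc(OC(=O)OCc2ccccc2)cc1 | intermediate
16 | tert-butyl (3S)-3-(4-{[(benzyloxy)carbonyl]oxy}phenyl)-3-(3,5-bis(benzyloxy)-4-{5,7-bis(benzyloxy)-2-[4-(benzyloxy)phenyl]-4-oxo-4H-chromen-8-yl}phenoxy)propanoate | CC(C)(C)OC(=O)C[C@@H](c1ccc(OC(=O)OCc2ccccc2)cc1)Oc1cc(OCc2ccccc2)c(-c2c(OCc3ccccc3)cc(OCc3ccccc3)c3c(=O)cc(-c4ccc(OCc5ccccc5)cc4)oc23)c(OCc2ccccc2)c1 | intermediate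
17 | (3S)-3-(4-{[(benzyloxy)carbonyl]oxy}phenyl)-3-(3,5-bis(benzyloxy)-4-{5,7-bis(benzyloxy)-2-[4-(benzyloxy)phenyl]-4-oxo-4H-chromen-8-yl}phenoxy)propanoic acid | OC(=O)C[C@@H](c1ccc(OC(=O)OCc2ccccc2)cc1)Oc1cc(OCc2ccccc2)c(-c2c(OCc3ccccc3)cc(OCc3ccccc3)c3c(=O)cc(-c4ccc(OCc5ccccc5)cc4)oc23)c(OCc2ccccc2)c1 | intermediate
18 | benzyl 4-[(2S)-5,7-bis(benzyloxy)-6-{5,7-bis(benzyloxy)-2-[4-(benzyloxy)phenyl]-4-oxo-4H-chromen-8-yl}-4-oxo-3,4-dihydro-2H-chromen-2-yl]phenyl carbonate | O=C1C[C@@H](c2ccc(OC(=O)OCc3ccccc3)cc2)Oc2cc(OCc3ccccc3)c(-c3c(OCc4ccccc4)cc(OCc4ccccc4)c4c(=O)cc(-c5ccc(OCc6ccccc6)cc5)oc34)c(OCc3ccccc3)c21 | intermediate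
19 | (2S)-5,7-dihydroxy-6-[5,7-dihydroxy-2-(4-hydroxyphenyl)-4-oxo-4H-chromen-8-yl]-2-(4-hydroxyphenyl)-2,3-dihydro-4H-chromen-4-one | O=C1C[C@@H](c2ccc(O)cc2)Oc2cc(O)c(-c3c(O)cc(O)c4c(=O)cc(-c5ccc(O)cc5)oc34)c(O)c21 | target

Total step count: 10
Longest linear sequence: 5 steps (steps 3, 4, 5, 9, 10; the branches through steps 1–2 and 6–8 are equally long)

Steps most likely to fail

1. Step 9. What may go wrong: β-elimination of the activated β-hydroxy ester to the cinnamate during the Mitsunobu stage, or erosion of C2 and ether cleavage by ionisation at the benzylic carbon while the tert-butyl ester is removed in TFA. Fallback, setting out from 9 and coming back at 17: 4-hydroxybenzaldehyde would be acylated with benzyl chloroformate to 4-formylphenyl benzyl carbonate F1. Brown allylation of F1 with the B-allyldiisopinocampheylborane derived from (−)-α-pinene should give (1R)-1-(4-{[(benzyloxy)carbonyl]oxy}phenyl)but-3-en-1-ol F2, which has no acidic α-hydrogens and cannot eliminate to a conjugated ester. Mitsunobu etherification of 9 with F2 (PPh3, DIAD, toluene) should give, with inversion, the (S)-homoallyl aryl ether F3. Lemieux–Johnson cleavage of the terminal alkene (OsO4 cat., NaIO4, 2,6-lutidine, dioxane/H2O) would give the (S)-β-aryloxy aldehyde F4, and Pinnick oxidation (NaClO2, NaH2PO4, 2-methylbut-2-ene) the acid 17. Acid 17 is then closed to 18 with TFAA alone at 0 °C, so that no TFA stage is needed.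

2. Step 5. What may go wrong: slow transmetalation at the doubly ortho-substituted boron centre with competing protodeboronation, so that the hindered biaryl bond is not formed. Fallback, setting out from 5 and coming back at 8: 5 would be lithiated as in step 4 to aryllithium 6 and transmetalated with ZnCl2 to {2,6-bis(benzyloxy)-4-[(triisopropylsilyl)oxy]phenyl}zinc chloride F5. Negishi coupling of F5 with iodide 3 (Pd2(dba)3, RuPhos, THF, 65 °C), which runs without water or base and has no protodemetalation channel of this kind, should give 8. Desilylation of 8 with TBAF then gives 9 as in step 5.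

3. Step 4. What may go wrong: deprotonation at a benzylic CH2 of the benzyl ethers followed by Wittig rearrangement, or metalation next to the silyloxy group instead of between the two benzyloxy groups. Fallback, setting out from 5 and coming back at 7: electrophilic bromination of 5 (NBS, MeCN, 0 °C) should occur para to the silyloxy group, at the carbon between the two benzyloxy groups, because the triisopropylsilyl group shields its own ortho positions, giving [4-bromo-3,5-bis(benzyloxy)phenoxy]triisopropylsilane F6. Bromine–lithium exchange (n-BuLi, THF, −78 °C), which is much faster than any deprotonation, would give aryllithium 6, and B(OiPr)3 followed by hydrolysis gives 7.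

Further compounds
F1 | step 9 | 4-formylphenyl benzyl carbonate | O=Cc1ccc(OC(=O)OCc2ccccc2)cc1
F2 | step 9 | (1R)-1-(4-{[(benzyloxy)carbonyl]oxy}phenyl)but-3-en-1-ol | C=CC[C@@H](O)c1ccc(OC(=O)OCc2ccccc2)cc1
F3 | step 9 | benzyl 4-[(1S)-1-(3,5-bis(benzyloxy)-4-{5,7-bis(benzyloxy)-2-[4-(benzyloxy)phenyl]-4-oxo-4H-chromen-8-yl}phenoxy)but-3-en-1-yl]phenyl carbonate | C=CC[C@@H](c1ccc(OC(=O)OCc2ccccc2)cc1)Oc1cc(OCc2ccccc2)c(-c2c(OCc3ccccc3)cc(OCc3ccccc3)c3c(=O)cc(-c4ccc(OCc5ccccc5)cc4)oc23)c(OCc2ccccc2)c1
F4 | step 9 | benzyl 4-[(1S)-1-(3,5-bis(benzyloxy)-4-{5,7-bis(benzyloxy)-2-[4-(benzyloxy)phenyl]-4-oxo-4H-chromen-8-yl}phenoxy)-3-oxopropyl]phenyl carbonate | O=CC[C@@H](c1ccc(OC(=O)OCc2ccccc2)cc1)Oc1cc(OCc2ccccc2)c(-c2c(OCc3ccccc3)cc(OCc3ccccc3)c3c(=O)cc(-c4ccc(OCc5ccccc5)cc4)oc23)c(OCc2ccccc2)c1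
F5 | step 5 | {2,6-bis(benzyloxy)-4-[(triisopropylsilyl)oxy]phenyl}zinc chloride | Cl[Zn]c1c(OCc2ccccc2)cc(O[Si](C(C)C)(C(C)C)C(C)C)cc1OCc1ccccc1
F6 | step 4 | [4-bromo-3,5-bis(benzyloxy)phenoxy]triisopropylsilane | CC(C)[Si](C(C)C)(C(C)C)Oc1cc(OCc2ccccc2)c(Br)c(OCc2ccccc2)c1
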